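**Retrosynthetic overview**
- Target 18 comes from phenol 17 by removal of three benzyl ethers; the C2 hydroxyl of ring A comes from the C2 bromide of 15 by borylation and oxidation.
- Ring A of 15 is made from pyronyl ester 11 and methyl 3-bromopropiolate 13 by (4+2) cycloaddition across pyrone C3 and C6 and loss of CO2, which forms C2–C3 and C1–C6 of ring A.
- The strategy rests on the run C3(CH3)–C4(O-acyl)–C5(H)–C6(CH3) of ring A, which is C3–C6 of 4-hydroxy-3,6-dimethyl-2-pyrone 4; its acidic 4-hydroxyl takes the ring B acyl group before ring A exists.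
- 11 comes from 4 (two steps from triacetic acid lactone 1) and acid 9 (benzylation, formylation and oxidation of 5-methylpyrogallol 5). Ring B and the pyrone are bought as rings; ring A is the only ring formed (step 8).

Key step: step 8

Remark: ring A is numbered C1 (CO2Me), C2 (OH), C3 (CH3), C4 (ester oxygen), C5 (H), C6 (CH3); the target has no stereocentre, and the bridged intermediate 14 is racemic and loses both of its stereocentres within step 8.

**Route**

Step 1
Reactants: 1 4-hydroxy-6-methyl-2H-pyran-2-one (triacetic acid lactone)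
Product: 3 4-hydroxy-6-methyl-3-[(phenylsulfanyl)methyl]-2H-pyran-2-one, via 3-methylidene pyrandione 2 (not isolated)
Conditions: (CH2O)n, PhSH (excess), piperidine (cat.), AcOH (cat.), EtOH, reflux
Reagents that add atoms: formaldehyde (as paraformaldehyde), C=O; thiophenol, Sc1ccccc1
Why: Knoevenagel condensation of the acidic C3–H of 1 with formaldehyde gives the methylidene dione 2, which is trapped at once by thia-Michael addition of thiophenol, so that one carbon is placed at C3 only and the excess thiol outruns addition of a second pyrone.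

Step 2
Reactants: 3 4-hydroxy-6-methyl-3-[(phenylsulfanyl)methyl]-2H-pyran-2-one
Product: 4 4-hydroxy-3,6-dimethyl-2H-pyran-2-one
Conditions: Raney Ni (W-2, acetone-deactivated), EtOH, reflux
Reagents that add atoms: none
Why: Raney nickel desulfurisation cleaves the activated C–S bond and leaves the C3 methyl group, and the deactivated catalyst should not reduce the pyrone ring.

Step 3
Reactants: 5 5-methylbenzene-1,2,3-triol (5-methylpyrogallol)
Product: 6 1,2,3-tris(benzyloxy)-5-methylbenzene
Conditions: BnBr, K2CO3, DMF, 60 °C, under argon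
Reagents that add atoms: benzyl bromide, BrCc1ccccc1
Why: Williamson etherification of the three phenols, run under argon because the pyrogallol anion is air-sensitive, gives benzyl ethers that are all removed together in the last step.

Step 4
Reactants: 6 1,2,3-tris(benzyloxy)-5-methylbenzene
Product: 8 2,3,4-tris(benzyloxy)-6-methylbenzaldehyde, via aryl iminium chloride 7 (not isolated)
Conditions: POCl3, DMF, 0 to 75 °C; then aq. NaOAc
Reagents that add atoms: N,N-dimethylformamide, CN(C)C=O (formyl carbon); water, O (aldehyde oxygen); phosphoryl chloride, O=P(Cl)(Cl)Cl (chloride counter-ion of 7 only)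
Why: Vilsmeier–Haack formylation occurs at the only kind of free ring position (C4, equivalent to C6), which is ortho and para to benzyloxy groups, and aqueous NaOAc hydrolyses iminium salt 7 to the aldehyde.

Step 5
Reactants: 8 2,3,4-tris(benzyloxy)-6-methylbenzaldehyde
Product: 9 2,3,4-tris(benzyloxy)-6-methylbenzoic acid
Conditions: NaClO2, NaH2PO4, 2-methyl-2-butene, t-BuOH/THF/H2O, rt
Reagents that add atoms: sodium chlorite, [Na+].[O-]Cl=O
Why: Pinnick oxidation converts the hindered aryl aldehyde to the acid without touching the benzyl ethers or the electron-rich ring, because 2-methyl-2-butene consumes the HOCl formed.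

Step 6
Reactants: 9 2,3,4-tris(benzyloxy)-6-methylbenzoic acid; 4 4-hydroxy-3,6-dimethyl-2H-pyran-2-one
Product: 11 3,6-dimethyl-2-oxo-2H-pyran-4-yl 2,3,4-tris(benzyloxy)-6-methylbenzoate, via acid chloride 10 (not isolated)
Conditions: (COCl)2, DMF (cat.), CH2Cl2, 0 °C to rt; evaporate; then 4, Et3N, DMAP (cat.), CH2Cl2, 0 °C to rt
Reagents that add atoms: oxalyl chloride, ClC(=O)C(Cl)=O (supplies the chlorine of 10; no atom of it stays in 11)
Why: Acid chloride 10 acylates the acidic 4-hydroxyl of the pyrone (a vinylogous carboxylic acid) under nucleophilic catalysis by DMAP, and the 3-methyl group leaves no free C3 position for acyl transfer to carbon.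

Step 7
Reactants: 12 methyl propiolate
Product: 13 methyl 3-bromopropiolate
Conditions: NBS, AgNO3 (10 mol %), acetone, rt; distil under reduced pressure (lachrymator)
Reagents that add atoms: N-bromosuccinimide, O=C1CCC(=O)N1Br
Why: AgNO3-catalysed electrophilic bromination of the terminal alkyne C–H with NBS is the standard preparation of 1-bromoalkynes and tolerates the ester.

Step 8
Reactants: 11 3,6-dimethyl-2-oxo-2H-pyran-4-yl 2,3,4-tris(benzyloxy)-6-methylbenzoate; 13 methyl 3-bromopropiolate
Product: 15 methyl 2-bromo-3,6-dimethyl-4-{[2,3,4-tris(benzyloxy)-6-methylbenzoyl]oxy}benzoate, via bridged lactone cycloadduct 14 (not isolated)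
Conditions: 13 (4 equiv, added in portions), BHT (cat.), toluene, sealed tube, 140 °C
Reagents that add atoms: none
Why: The s-cis diene C3=C4–C5=C6 held in the pyrone adds thermally in a concerted, asynchronous (4+2) step to the alkyne of 13 to give the 2-oxabicyclo[2.2.2]octadienone 14, whose lactone bridge is then expelled as CO2 in a retro-(4+2) step, so the benzene arrives at the right oxidation level without an oxidant. The closest known reaction type is the Diels–Alder reaction of 2-pyrones with propiolates and acetylenedicarboxylates followed by CO2 extrusion to benzoates, and 3-bromopropiolates are established dienophiles. Ring A is closed as a six-membered carbocycle by intermolecular (4+2) annulation, the new bonds being C2–C3 and C1–C6 of ring A, and it becomes aromatic on loss of the O1–C2 bridge of the pyrone. No stereocentre is kept, since the two bridgehead carbons of 14 form as a racemic pair fixed by the bicycle and both become sp2 on loss of CO2. The selectivity needed is regiochemical (bromine-bearing alkyne carbon to pyrone C3, ester-bearing alkyne carbon to pyrone C6); the ring oxygen and the 4-acyloxy group should secure it by placing the largest HOMO coefficient at C3, which pairs with the β-carbon of the propiolate where the LUMO coefficient is largest. The 3-methyl group also blocks O-to-C acyl migration in the pyrone during heating.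

Step 9
Reactants: 15 methyl 2-bromo-3,6-dimethyl-4-{[2,3,4-tris(benzyloxy)-6-methylbenzoyl]oxy}benzoate
Product: 16 methyl 3,6-dimethyl-2-(4,4,5,5-tetramethyl-1,3,2-dioxaborolan-2-yl)-4-{[2,3,4-tris(benzyloxy)-6-methylbenzoyl]oxy}benzoate
Conditions: B2pin2, Pd2(dba)3 (cat.), XPhos, KOAc, 1,4-dioxane, 100 °C
Reagents that add atoms: bis(pinacolato)diboron, CC1(C)OB(OC1(C)C)B1OC(C)(C)C(C)(C)O1
Why: Miyaura borylation (oxidative addition of zerovalent palladium into the C–Br bond ortho to the ester, acetate-assisted transmetalation with B2pin2, reductive elimination) is run with the bulky biaryl phosphine XPhos because the bromide is flanked by CO2Me and CH3, and KOAc is too weak a base to cleave either ester.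

Step 10
Reactants: 16 the pinacol boronate
Product: 17 methyl 2-hydroxy-3,6-dimethyl-4-{[2,3,4-tris(benzyloxy)-6-methylbenzoyl]oxy}benzoate
Conditions: NaBO3·4H2O, THF/H2O (1:1), rt
Reagents that add atoms: sodium perborate (NaBO3·4H2O), [Na+].[O-]OB=O
Why: Perborate oxidation of the aryl boronate (1,2-shift of the aryl group from boron to oxygen, then hydrolysis) gives the phenol under mild conditions that should spare the methyl ester and the hindered depside ester.

Step 11
Reactants: 17 methyl 2-hydroxy-3,6-dimethyl-4-{[2,3,4-tris(benzyloxy)-6-methylbenzoyl]oxy}benzoate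
Product: 18 methyl 2-hydroxy-3,6-dimethyl-4-[(2,3,4-trihydroxy-6-methylbenzoyl)oxy]benzoate (target)
Conditions: H2 (1 atm), 10% Pd/C, EtOAc/THF, rt; filter under argon
Reagents that add atoms: none
Why: Hydrogenolysis of the three benzyl ethers over Pd/C leaves the aryl and methyl esters intact and frees the air-sensitive pyrogallol unit in a neutral medium from which it is isolated by filtration and evaporation.

**Compound list**
1 | 4-hydroxy-6-methyl-2H-pyran-2-one (triacetic acid lactone) | CC1=CC(O)=CC(=O)O1 | starting material
2 | 6-methyl-3-methylidene-2H-pyran-2,4(3H)-dione | CC1=CC(=O)C(=C)C(=O)O1 | intermediate (not isolated)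
3 | 4-hydroxy-6-methyl-3-[(phenylsulfanyl)methyl]-2H-pyran-2-one | CC1=CC(O)=C(CSc2ccccc2)C(=O)O1 | intermediate
4 | 4-hydroxy-3,6-dimethyl-2H-pyran-2-one | CC1=CC(O)=C(C)C(=O)O1 | intermediate
5 | 5-methylbenzene-1,2,3-triol (5-methylpyrogallol) | Cc1cc(O)c(O)c(O)c1 | starting material
6 | 1,2,3-tris(benzyloxy)-5-methylbenzene | Cc1cc(OCc2ccccc2)c(OCc2ccccc2)c(OCc2ccccc2)c1 | intermediate
7 | N-[2,3,4-tris(benzyloxy)-6-methylbenzylidene]-N-methylmethanaminium chloride | C[N+](C)=Cc1c(C)cc(OCc2ccccc2)c(OCc2ccccc2)c1OCc1ccccc1.[Cl-] | intermediate (not isolated)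
8 | 2,3,4-tris(benzyloxy)-6-methylbenzaldehyde | O=Cc1c(C)cc(OCc2ccccc2)c(OCc2ccccc2)c1OCc1ccccc1 | intermediate
9 | 2,3,4-tris(benzyloxy)-6-methylbenzoic acid | OC(=O)c1c(C)cc(OCc2ccccc2)c(OCc2ccccc2)c1OCc1ccccc1 | intermediate
10 | 2,3,4-tris(benzyloxy)-6-methylbenzoyl chloride | ClC(=O)c1c(C)cc(OCc2ccccc2)c(OCc2ccccc2)c1OCc1ccccc1 | intermediate (not isolated)
11 | 3,6-dimethyl-2-oxo-2H-pyran-4-yl 2,3,4-tris(benzyloxy)-6-methylbenzoate | CC1=CC(OC(=O)c2c(C)cc(OCc3ccccc3)c(OCc3ccccc3)c2OCc2ccccc2)=C(C)C(=O)O1 | intermediate
12 | methyl propiolate | COC(=O)C#C | starting material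
13 | methyl 3-bromopropiolate | COC(=O)C#CBr | intermediate
14 | methyl 5-bromo-1,4-dimethyl-3-oxo-8-{[2,3,4-tris(benzyloxy)-6-methylbenzoyl]oxy}-2-oxabicyclo[2.2.2]octa-5,7-diene-6-carboxylate (racemic; one enantiomer drawn) | C[C@]12OC(=O)[C@](C)(C(OC(=O)c3c(C)cc(OCc4ccccc4)c(OCc4ccccc4)c3OCc3ccccc3)=C1)C(Br)=C2C(=O)OC | intermediate (not isolated)
15 | methyl 2-bromo-3,6-dimethyl-4-{[2,3,4-tris(benzyloxy)-6-methylbenzoyl]oxy}benzoate | COC(=O)c1c(C)cc(OC(=O)c2c(C)cc(OCc3ccccc3)c(OCc3ccccc3)c2OCc2ccccc2)c(C)c1Br | intermediate
16 | methyl 3,6-dimethyl-2-(4,4,5,5-tetramethyl-1,3,2-dioxaborolan-2-yl)-4-{[2,3,4-tris(benzyloxy)-6-methylbenzoyl]oxy}benzoate | COC(=O)c1c(C)cc(OC(=O)c2c(C)cc(OCc3ccccc3)c(OCc3ccccc3)c2OCc2ccccc2)c(C)c1B2OC(C)(C)C(C)(C)O2 | intermediate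
17 | methyl 2-hydroxy-3,6-dimethyl-4-{[2,3,4-tris(benzyloxy)-6-methylbenzoyl]oxy}benzoate | COC(=O)c1c(C)cc(OC(=O)c2c(C)cc(OCc3ccccc3)c(OCc3ccccc3)c2OCc2ccccc2)c(C)c1O | intermediate
18 | methyl 2-hydroxy-3,6-dimethyl-4-[(2,3,4-trihydroxy-6-methylbenzoyl)oxy]benzoate | COC(=O)c1c(C)cc(OC(=O)c2c(C)cc(O)c(O)c2O)c(C)c1O | target

**Step count**
Total steps: 11. Longest linear sequence: 8 (steps 3, 4, 5, 6, 8, 9, 10, 11).

**Steps most likely to fail**

1. Step 8. The cycloaddition may be too slow on a diene that carries methyl groups at both termini and an acyloxy group that donates less than an alkoxy group, so that the bromoalkyne decomposes or polymerises first; addition in the opposite orientation is also possible. The fallback gives up the pyrone route to ring A and takes ring A as a bought arene. It sets out from acid 9, which is converted to acid chloride 10 as in step 6 and used to acylate commercial methyl 2,4-dihydroxy-3,6-dimethylbenzoate F1 with Et3N and DMAP (cat.) in CH2Cl2 at 0 °C. The 4-hydroxyl should react in preference to the 2-hydroxyl, which is hydrogen-bonded to the ester carbonyl and less nucleophilic. This classical depside esterification gives 17 directly; the route is rejoined at 17, and steps 1, 2 and 6 to 10 fall away.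

2. Step 9. Transmetalation at the di-ortho-substituted arylpalladium bromide may be slow, so that protodebromination or homocoupling takes over. The fallback sets out from 15 and replaces palladium catalysis by bromine–magnesium exchange with iPrMgCl·LiCl in THF at −40 °C, which the ortho ester accelerates. This gives the arylmagnesium chloride F2, which is quenched with B(OMe)3 to the dimethyl arylboronate F3 and oxidised in the same flask with aqueous NaBO3 to the phenol. The route is rejoined at 17, and step 10 falls away.

3. Step 1. The methylidene intermediate 2 may be captured by a second molecule of 1 faster than by the thiol, giving the methylene-bridged bis-pyrone, and the desulfurisation that follows may be accompanied by ring reduction. The fallback builds the pyrone ring instead of methylating it. It sets out from commercial ethyl 2-methylacetoacetate F4, whose sodium lithium dianion F5 (NaH, then n-BuLi, THF, 0 °C) is acylated at the terminal methyl carbon with N-methoxy-N-methylacetamide; acidic work-up (aq. HCl) gives ethyl 2-methyl-3,5-dioxohexanoate F6. DBU in refluxing toluene then closes the lactone from the C5 enol oxygen onto the ester with loss of ethanol. The route is rejoined at 4, and steps 1 and 2 fall away.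

**Further compounds**
F1 | step 8 | methyl 2,4-dihydroxy-3,6-dimethylbenzoate (purchased) | COC(=O)c1c(C)cc(O)c(C)c1O
F2 | step 9 | [2-(methoxycarbonyl)-3,6-dimethyl-5-{[2,3,4-tris(benzyloxy)-6-methylbenzoyl]oxy}phenyl]magnesium chloride | COC(=O)c1c(C)cc(OC(=O)c2c(C)cc(OCc3ccccc3)c(OCc3ccccc3)c2OCc2ccccc2)c(C)c1[Mg]Cl
F3 | step 9 | methyl 2-(dimethoxyboranyl)-3,6-dimethyl-4-{[2,3,4-tris(benzyloxy)-6-methylbenzoyl]oxy}benzoate | COC(=O)c1c(C)cc(OC(=O)c2c(C)cc(OCc3ccccc3)c(OCc3ccccc3)c2OCc2ccccc2)c(C)c1B(OC)OC
F4 | step 1 | ethyl 2-methylacetoacetate (racemic, purchased) | CCOC(=O)C(C)C(C)=O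
F5 | step 1 | sodium lithium dianion of ethyl 2-methylacetoacetate | [Na+].[Li+].CCOC([O-])=C(C)C([O-])=C
F6 | step 1 | ethyl 2-methyl-3,5-dioxohexanoate (racemic) | CCOC(=O)C(C)C(=O)CC(C)=O
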